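The trap here is to treat the share of G in G plus Q as a fixed ratio of rates.

| flask | E | J | D | temperature | remark | time |
|---|---|---|---|---|---|---|
| south | 0.050 M | 0.055 M (fed, over 4.0 h) | 0.12 M | 12 °C | run made earlier |  |
| east | 0.050 M | 0.055 M (fed, over 4.0 h) | 0.19 M | 51 °C | run made earlier |  |
| south-west | 0.10 M | 0.055 M (fed, over 4.0 h) | 0.25 M | 12 °C | run made earlier |  |
| Saturday's | 0.050 M | 0.0550 M (fed, over 4.0 h) | 0.250 M | 15 °C |  | 30 h |
| Tuesday's | 0.050 M | 0.0550 M (fed, over 4.0 h) | 0.250 M | 35 °C |  | 30 h |
| Sunday's | 0.050 M | 0.0550 M (fed, over 4.0 h) | 0.250 M | 65 °C |  | 30 h |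
| Wednesday's | 0.050 M | 0.0550 M (fed, over 4.0 h) | 0.250 M | −5 °C |  | 30 h |
| Monday's | 0.050 M | 0.0550 M (fed, over 4.0 h) | 0.250 M | 20 °C |  | 30 h |
| Friday's | 0.050 M | 0.0550 M (fed, over 4.0 h) | 0.250 M | 50 °C |  | 30 h |

| run | time / h | G / % | Q / % |
|---|---|---|---|
| south | 12.0 | 5.5 | 4.9 |
| south | 25.0 | 14.5 | 11.9 |
| south | 30.0 | 15.0 | 11.1 |
| south | 50.0 | 19.7 | 17.2 |
| south | 60.0 | 20.9 | 19.6 |
| east | 2.00 | 7.1 | 25.2 |
| east | 4.00 | 13.9 | 42.7 |
| east | 5.00 | 17.7 | 47.4 |
| east | 6.00 | 16.7 | 50.6 |
| east | 10.0 | 17.5 | 61.1 |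
| south-west | 4.00 | 1.0 | 4.9 |
| south-west | 8.00 | 5.7 | 6.9 |
| south-west | 15.0 | 8.2 | 12.4 |
| south-west | 30.0 | 15.0 | 21.6 |
| south-west | 60.0 | 16.3 | 35.0 |

(readings scatter by 1 percentage point)

1. the flasks by share of G in all that became G or Q, highest first, at 30 h (Saturday's / Tuesday's / Sunday's / Wednesday's / Monday's / Friday's)
2. the share of G in all that became G or Q of the flask you put first, at 30 h
3. the share of G in all that became G or Q of the flask you put last, at 30 h

E goes two ways: with J to G, and with D to Q. J is fed for 4.0 h and also goes to Z and L. Two of us disagreed about what that means.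

The first takes the south-west run, with D as in these flasks and E at 0.10 M. Its share reads 41.0% at 30.0 h. She holds that both routes consume E, so the ratio carries over and every flask stays near that figure.

I answer with the east run, whose share reads 22.3% at 10.0 h, and I count half-lives. Let kQ be the rate constant of E + D → Q. I read it as Q formed, divided by time, mean E fraction and charged D. That gives 0.0314 /M/h at 12 °C and 0.784 /M/h at 51 °C. A straight line of ln kQ against temperature gives 0.00772 /M/h for Wednesday's and 2.49 /M/h for Sunday's.

Let τ be the half-life of E against Q with D as charged, a pseudo-first-order clock. Wednesday's τ is 359 h, and Sunday's is 1.11 h.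

I also assume J divides between E and D by their concentrations, with E decaying on the clock during the feed. For the east run this gives G of 18.2%, and the reading is 17.5%.

For Sunday's it gives 7.55%. Sunday's time is 26.9 half-lives, so I expect Q to take what G leaves and the share to equal that G. Wednesday's time is 0.0835 of a half-life, so I reckon its Q at 5.63%. I commit to a steady fall with temperature, and I set no figure for the top.

The forecast, Wednesday's > Saturday's > Monday's > Tuesday's > Friday's > Sunday's, with 47% and 9%, takes my side and puts its low above mine: “The share therefore falls steadily with temperature”.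

The flasks give Wednesday's > Saturday's > Monday's > Tuesday's > Friday's > Sunday's, from 47.3% down to 9.14%.

    E + J → G (k = 1.20 /M/h, Ea = 60.0 kJ/mol)
    D + J → Z (k = 0.440 /M/h, Ea = 80.0 kJ/mol)
    E + D → Q (k = 0.260 /M/h, Ea = 61.0 kJ/mol)
    2 J → L (k = 2.10 /M/h, Ea = 61.0 kJ/mol)
    (constants at 35 °C)

The ratio view has its region in Wednesday's, whose share reads 47.4% at 20 h and 47.3% at 30.0 h, with 78.8% of its J left at that second time. The clock's 5.63% for Wednesday's meets a Q of 5.27%. In a flask like Wednesday's with D cut to 0.062 M, τ stretches to 1450 h, so Q should be 1.43%. That flask gives Q of 1.33%, G of 4.88% and a share of 78.5%.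

(All runs were generated by integration for substances that don't exist; noise was put on by code.)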